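The diaryl ether oxygen is not made by coupling two arenes; ring B is built around it. Ring B is a hydroquinone whose oxygens at C2' and C5' are para and whose ether oxygen at C1' neighbours C2', the pattern of a Dötz benzannulation. In one operation a vinyl(methoxy)carbene complex of zerovalent chromium, a terminal aryloxyalkyne and one CO ligand form C5'–C6', C1'–C2' and C2'–C3' and close ring B as a 4-methoxyphenol. The precursor is the ethynyl ether of the fully brominated, O-methylated ring A phenol. Demethylation and tribromination of ring B finish the synthesis.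

Key step: step 7

Numbering used: ring A is C1 (OH), C2 (Br), C3 (H), C4 (ether O), C5 (Br), C6 (Br); ring B is C1' (ether O), C2' (OH), C3' (Br), C4' (Br), C5' (OH), C6' (Br).

Assumption: 2,6-dibromoanisole is taken as a purchasable starting material. The target has no stereocentre; dibromide 8 is racemic and its stereocentre disappears in the same flask.

Step 1
Reactants: 1 1,3-dibromo-2-methoxybenzene (2,6-dibromoanisole)
Product: 3 3,5-dibromo-4-methoxyphenol, via the aryl pinacol boronate 2 (not isolated)
Conditions: [Ir(OMe)(cod)]2 (1.5 mol%), dtbpy (3 mol%), B2pin2 (0.7 equiv), THF, 80 °C; then KHSO5 (as 2KHSO5·KHSO4·K2SO4), acetone/H2O, rt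
Reagents that add atoms: potassium peroxymonosulfate KHSO5, [K+].[O-]S(=O)(=O)OO
Why: Iridium-catalysed aromatic C–H borylation is sterically controlled and should take the only hydrogen of 1 without an ortho neighbour (para to OMe), and oxidation of the C–B bond by peroxymonosulfate in the same flask then delivers the phenol (one-pot C–H borylation/oxidation).

Step 2
Reactants: 3 3,5-dibromo-4-methoxyphenol
Product: 4 2,3,5-tribromo-4-methoxyphenol
Conditions: NBS (1.0 equiv), i-Pr2NH (10 mol%), CH2Cl2, 0 °C
Reagents that add atoms: N-bromosuccinimide, O=C1CCC(=O)N1Br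
Why: Electrophilic aromatic bromination directed by the free hydroxyl group, whose para position is blocked and whose two ortho positions are equivalent, so that one equivalent of NBS with a catalytic secondary amine should stop at the ortho-monobromide.

Step 3
Reactants: 4 2,3,5-tribromo-4-methoxyphenol; 5 1,2-dibromoethane
Product: 6 1,3,4-tribromo-5-(2-bromoethoxy)-2-methoxybenzene
Conditions: 5 (6 equiv), K2CO3, MeCN, 80 °C
Reagents that add atoms: none
Why: Williamson ether synthesis (SN2) of the readily ionised, acidic phenol, with the dihalide in excess so that its second bromide is not displaced.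

Step 4
Reactants: 6 1,3,4-tribromo-5-(2-bromoethoxy)-2-methoxybenzene
Product: 7 1,3,4-tribromo-5-(ethenyloxy)-2-methoxybenzene
Conditions: KOtBu (1.5 equiv), THF, 0 °C → rt
Reagents that add atoms: none
Why: Base-induced E2 dehydrobromination, in which tert-butoxide removes a proton beside oxygen while bromide leaves, is the standard route from 2-aryloxyethyl bromides to aryl vinyl ethers and leaves aryl bromides untouched at this temperature.

Step 5
Reactants: 7 1,3,4-tribromo-5-(ethenyloxy)-2-methoxybenzene
Product: 10 1,3,4-tribromo-5-(ethynyloxy)-2-methoxybenzene, via the 1,2-dibromoethyl ether 8 (not isolated), via the (Z)-2-bromovinyl ether 9 (not isolated)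
Conditions: Br2 (1.0 equiv), CH2Cl2, –78 °C; evaporate cold; KOtBu (3 equiv), THF, –78 → 0 °C; pH 7 buffer; kept cold in solution and used directly
Reagents that add atoms: none
Why: Bromine adds to the electron-rich enol ether double bond far faster than it attacks the deactivated ring, and two successive E2 dehydrobrominations with tert-butoxide (the second an anti elimination from the (Z)-2-bromovinyl ether) give the alkyne, the classical dibromide route to aryloxyacetylenes, without any organolithium reagent that would exchange the aryl bromides.

Step 6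
Reactants: 11 Cr(CO)6; 12 CH2=CHMgBr
Product: 14 pentacarbonyl[methoxy(vinyl)carbene]chromium, via the bromomagnesium acylchromate 13 (not isolated)
Conditions: CH2=CHMgBr (1.0 M in THF), THF, 0 °C → rt; evaporate; Me3OBF4, CH2Cl2/H2O, 0 °C; rapid filtration through silica (pentane), used at once
Reagents that add atoms: trimethyloxonium tetrafluoroborate, C[O+](C)C.F[B-](F)(F)F
Why: Fischer carbene synthesis, in which the vinyl nucleophile adds to a CO ligand of Cr(CO)6 and the resulting acylchromate is alkylated on oxygen by the hard oxonium salt; the complex is taken on at once because it does not keep.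

Step 7
Reactants: 10 1,3,4-tribromo-5-(ethynyloxy)-2-methoxybenzene; 14 pentacarbonyl[methoxy(vinyl)carbene]chromium
Product: 16 4-methoxy-2-(2,3,5-tribromo-4-methoxyphenoxy)phenol, via its tricarbonylchromium complex 15 (not isolated)
Conditions: 14 (2 equiv, two portions), degassed THF (0.05 M), 50 °C, Ar; then air, rt
Reagents that add atoms: none
Why: Thermal loss of one CO from 14 frees a site on zerovalent chromium, and 10 inserts so that its CH carbon bonds to the carbene carbon (C5'–C6') and its aryloxy-bearing carbon becomes the new carbene carbon C1'. Uptake of CO at C1' gives a chromium-bound dienylketene (C1'–C2'), which closes ring B and tautomerises to the phenol, held first as the Cr(CO)3 complex 15 and set free by air. The closest known reaction is the Dötz benzannulation of alkenyl(alkoxy)carbene complexes of chromium with terminal alkynes, which gives 4-methoxyphenols. The six-membered ring B closes by 6π-electrocyclisation of the dienylketene onto the vinyl terminus (C2'–C3'); no stereocentre is formed. The step needs one sense of alkyne insertion, and both the terminal alkyne (hydrogen, the small group, next to the methoxy-bearing carbon) and the ynol ether polarisation (nucleophilic CH carbon toward the electrophilic carbene carbon) place the aryloxy group at C1' beside the new hydroxyl. Freshly made 14 is used in excess because it is short-lived and 10 is the more valuable partner.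

Step 8
Reactants: 16 4-methoxy-2-(2,3,5-tribromo-4-methoxyphenoxy)phenol
Product: 17 2-(2,3,5-tribromo-4-hydroxyphenoxy)benzene-1,4-diol
Conditions: BBr3 (5 equiv), CH2Cl2, –78 °C → rt; then H2O, 0 °C
Reagents that add atoms: none
Why: Lewis-acid ether cleavage, in which BBr3 binds each methoxy oxygen and bromide removes the methyl group by SN2, while the diaryl ether link and the aryl bromides are inert.

Step 9
Reactants: 17 2-(2,3,5-tribromo-4-hydroxyphenoxy)benzene-1,4-diol
Product: 18 2,3,5-tribromo-6-(2,3,5-tribromo-4-hydroxyphenoxy)benzene-1,4-diol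
Conditions: Br2 (3.05 equiv), AcOH, 15 °C → rt, dark; aq. Na2S2O4 wash
Reagents that add atoms: bromine, BrBr
Why: Electrophilic aromatic bromination, in which each free position of ring B is ortho to a hydroxyl group of the hydroquinone and reacts much faster than C3 of ring A (meta to its hydroxyl group in a tribrominated ring), and the dithionite wash reduces any quinone formed by over-oxidation back to the hydroquinone.

Compound list
1 | 1,3-dibromo-2-methoxybenzene (2,6-dibromoanisole) | COc1c(Br)cccc1Br | starting material
2 | 2-(3,5-dibromo-4-methoxyphenyl)-4,4,5,5-tetramethyl-1,3,2-dioxaborolane (not isolated) | COc1c(Br)cc(cc1Br)B1OC(C)(C)C(C)(C)O1 | intermediate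
3 | 3,5-dibromo-4-methoxyphenol | COc1c(Br)cc(O)cc1Br | intermediate
4 | 2,3,5-tribromo-4-methoxyphenol | COc1c(Br)cc(O)c(Br)c1Br | intermediate
5 | 1,2-dibromoethane | BrCCBr | starting material
6 | 1,3,4-tribromo-5-(2-bromoethoxy)-2-methoxybenzene | COc1c(Br)cc(OCCBr)c(Br)c1Br | intermediate
7 | 1,3,4-tribromo-5-(ethenyloxy)-2-methoxybenzene | COc1c(Br)cc(OC=C)c(Br)c1Br | intermediate
8 | 1,3,4-tribromo-5-(1,2-dibromoethoxy)-2-methoxybenzene (racemic, not isolated) | COc1c(Br)cc(OC(Br)CBr)c(Br)c1Br | intermediate
9 | 1,3,4-tribromo-5-{[(Z)-2-bromoethenyl]oxy}-2-methoxybenzene (not isolated) | COc1c(Br)cc(O/C=C\Br)c(Br)c1Br | intermediate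
10 | 1,3,4-tribromo-5-(ethynyloxy)-2-methoxybenzene (ring A ynol ether) | COc1c(Br)cc(OC#C)c(Br)c1Br | intermediate
11 | Cr(CO)6 (hexacarbonylchromium) | O=C=[Cr](=C=O)(=C=O)(=C=O)(=C=O)=C=O | starting material
12 | CH2=CHMgBr (vinylmagnesium bromide) | C=C[Mg]Br | starting material
13 | bromomagnesium salt of pentacarbonyl(acryloyl)chromate, drawn as (CO)5Cr=C(OMgBr)CH=CH2 (not isolated) | C=CC(O[Mg]Br)=[Cr](=C=O)(=C=O)(=C=O)(=C=O)=C=O | intermediate
14 | pentacarbonyl[methoxy(vinyl)carbene]chromium | COC(C=C)=[Cr](=C=O)(=C=O)(=C=O)(=C=O)=C=O | intermediate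
15 | tricarbonyl[η6-4-methoxy-2-(2,3,5-tribromo-4-methoxyphenoxy)phenol]chromium, Cr(CO)3 on ring B, drawn as arene plus Cr(CO)3 fragment (not isolated) | COc1c(Br)cc(Oc2cc(OC)ccc2O)c(Br)c1Br.O=C=[Cr](=C=O)=C=O | intermediate
16 | 4-methoxy-2-(2,3,5-tribromo-4-methoxyphenoxy)phenol | COc1c(Br)cc(Oc2cc(OC)ccc2O)c(Br)c1Br | intermediate
17 | 2-(2,3,5-tribromo-4-hydroxyphenoxy)benzene-1,4-diol | Oc1ccc(O)c(Oc2cc(Br)c(O)c(Br)c2Br)c1 | intermediate
18 | 2,3,5-tribromo-6-(2,3,5-tribromo-4-hydroxyphenoxy)benzene-1,4-diol | Oc1c(Br)cc(Oc2c(O)c(Br)c(Br)c(O)c2Br)c(Br)c1Br | target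

Total step count: 9. Longest linear sequence: 8 (steps 1–5, 7, 8, 9); step 6 is a one-step side branch.

Steps most likely to fail

Step 7. The unsubstituted vinylcarbene complex may oligomerise through its unhindered β-carbon, or the sequence may stall after alkyne insertion at the aryloxy-stabilised vinylcarbene before CO is taken up, so that benzannulation is outrun. The fallback sets out from 10 and 11 and returns at 16; it forms the same three bonds with a β-silylated carbene complex. (E)-(2-Bromovinyl)trimethylsilane is treated with t-BuLi (Et2O, –78 °C) to give [(E)-2-(trimethylsilyl)ethenyl]lithium F1, which adds to 11 to give the lithium acylchromate F2. Me3OBF4 converts it into pentacarbonyl{methoxy[(E)-2-(trimethylsilyl)ethenyl]carbene}chromium F3, a β-substituted alkenylcarbene complex that is far more persistent than 14. Benzannulation of F3 with 10 (THF, 50 °C, then air) is known chemistry for such silylvinyl complexes. The cyclohexadienone formed after ring closure aromatises by a 1,3-shift of silicon from C3' to the C2' oxygen, which should give the aryl silyl ether [4-methoxy-2-(2,3,5-tribromo-4-methoxyphenoxy)phenoxy]trimethylsilane F4 with hydrogen at C3'. K2CO3 in MeOH removes the silyl group and gives 16.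

Step 5. tert-Butoxide may substitute the α-bromo ether instead of eliminating, the second elimination may stay incomplete, or the terminal ynol ether may oligomerise during work-up. The fallback sets out from 4 and returns at 17; the alkyne is given up and the ether bond is made to a preformed ring B. Cu(OAc)2-mediated O-arylation of 4 with 2,5-dimethoxyphenylboronic acid (pyridine, 4 Å molecular sieves, CH2Cl2, air, rt; Chan–Lam–Evans coupling, under which aryl bromides do not react) should give 1,3,4-tribromo-5-(2,5-dimethoxyphenoxy)-2-methoxybenzene F5. BBr3 (CH2Cl2, –78 °C → rt) cleaves its three methyl ethers and gives 17.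

Step 9. Br2 may oxidise the hydroquinone ring to the quinone, after which bromide can displace the ring A aryloxy group from the quinone, or bromination may continue at C3 of ring A. The fallback sets out from 16 and returns at 18; bromination is done before demethylation. Br2 (3 equiv, AcOH, rt) acts on ring B of 16 while the C5' oxygen and the ring A oxygen are still methylated, so that no hydroquinone is present, and should give 2,3,5-tribromo-4-methoxy-6-(2,3,5-tribromo-4-methoxyphenoxy)phenol F6. BBr3 then removes both methyl groups and gives 18.

Further compounds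
F1 | step 7 | [(E)-2-(trimethylsilyl)ethenyl]lithium | [Li]/C=C/[Si](C)(C)C
F2 | step 7 | lithium salt of pentacarbonyl[(E)-3-(trimethylsilyl)acryloyl]chromate, drawn as (CO)5Cr=C(OLi)CH=CHSiMe3 | C[Si](C)(C)/C=C/C(O[Li])=[Cr](=C=O)(=C=O)(=C=O)(=C=O)=C=O
F3 | step 7 | pentacarbonyl{methoxy[(E)-2-(trimethylsilyl)ethenyl]carbene}chromium | COC(/C=C/[Si](C)(C)C)=[Cr](=C=O)(=C=O)(=C=O)(=C=O)=C=O
F4 | step 7 | [4-methoxy-2-(2,3,5-tribromo-4-methoxyphenoxy)phenoxy]trimethylsilane | COc1ccc(O[Si](C)(C)C)c(Oc2cc(Br)c(OC)c(Br)c2Br)c1
F5 | step 5 | 1,3,4-tribromo-5-(2,5-dimethoxyphenoxy)-2-methoxybenzene | COc1c(Br)cc(Oc2cc(OC)ccc2OC)c(Br)c1Br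
F6 | step 9 | 2,3,5-tribromo-4-methoxy-6-(2,3,5-tribromo-4-methoxyphenoxy)phenol | COc1c(Br)cc(Oc2c(O)c(Br)c(Br)c(OC)c2Br)c(Br)c1Br
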